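**Retrosynthetic overview**
1. The carbocycle and all four stereocentres are bought as (−)-quinic acid 1; no carbocyclic ring is built.
2. The only ring formed is the bridging γ-lactone of quinide 2, closed first; it masks CO2H and 5-OH together and leaves the cis-3,4-diol and the hindered tertiary 1-OH.
3. Key disconnection: the two ester C–O bonds at O3 and O4, traced back to 2 and two molecules of O-benzylvanillin 3 at the aldehyde oxidation level; forward, acyl azolium 4 acylates 2 twice (through mono-ester 5) to give diester lactone 6.
4. Last disconnection: the benzyl ethers (removal gives 7) and the lactone C–O bond, which water reopens to release 5-OH and CO2H of Burkinabin A 8.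

Assumption: locants follow quinic acid (C1 carries CO2H and OH; 3-O and 4-O cis; 5-OH trans to 4-O and cis to CO2H), so the given SMILES is 3,4-di-O-vanilloyl-(−)-quinic acid 8 with the ring stereocentres of 1 unchanged.

**Route**

Step 1
Reactants: 1 (−)-quinic acid
Product: 2 1,5-quinide (quinic acid 1,5-γ-lactone)
Conditions: TsOH·H2O (5 mol %), toluene/DMF 3:1, reflux, Dean–Stark, 16 h
Reagents that add atoms: none
Why: Acid-catalysed Fischer lactonisation driven by azeotropic removal of water; only 5-OH is cis to CO2H, so only the 1,5-γ-lactone can close, and because the new bond is acyl C–O no stereocentre is touched.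

Step 2
Reactants: 2 1,5-quinide; 3 4-benzyloxy-3-methoxybenzaldehyde (O-benzylvanillin)
Product: 6 dibenzyl diester lactone 3,4-bis-O-(4-benzyloxy-3-methoxybenzoyl)-1,5-quinide, via acyl triazolium iodide 4 (not isolated), via quinide 3-O-mono-ester 5 (not isolated)
Conditions: 3 (2.4 equiv), 1,4-dimethyl-1,2,4-triazolium iodide (20 mol %), DBU (1,8-diazabicyclo[5.4.0]undec-7-ene, 0.5 equiv), 3,3',5,5'-tetra-tert-butyldiphenoquinone (2.4 equiv), 4 Å MS, THF/DMF 4:1, rt → 40 °C, 24–48 h
Reagents that add atoms: none
Why: Proposed new method: a site-selective, oxidative carbene-catalysed double esterification of an unprotected triol lactone, in which the triazolylidene adds to 3, the adduct is oxidised by the diphenoquinone to acyl azolium 4, and 4 transfers its aroyl group first to the equatorial 3-OH (hydrogen-bond activated by the carbene/DBU and by the cis 4-OH) to give 5 and in a second turnover to the axial 4-OH, while the tertiary α-hydroxy-lactone 1-OH is too hindered for the bulky, weakly electrophilic acyl azolium; the closest known reaction type is the carbene-catalysed oxidative esterification of aryl aldehydes with simple alcohols using the same quinone, not yet shown as a double acylation of quinide or any cyclitol lactone; only acyl C–O bonds form, so C3 and C4 keep their configuration.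

Step 3
Reactants: 6 3,4-bis-O-(4-benzyloxy-3-methoxybenzoyl)-1,5-quinide
Product: 8 Burkinabin A, via 3,4-di-O-vanilloyl-1,5-quinide 7 (not isolated)
Conditions: H2 (1 atm), 10% Pd/C, THF/1 M aq HCl 1:1, rt, 3 h; filter; filtrate rt → 35 °C, 3–5 d; C18 chromatography (H2O/MeCN, 0.1% HCO2H)
Reagents that add atoms: water (O)
Why: Hydrogenolysis of the two benzyl aryl ethers on palladium leaves the aroyl esters (non-benzylic alkyl C–O) intact, and the strained bicyclic lactone then undergoes acid-catalysed acyl–oxygen (A_AC2) hydrolysis in the water-rich medium, where acyl migration is slow, so the C5–O bond and every stereocentre are unchanged.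

**Compound list**
1 | (−)-quinic acid, (1S,3R,4S,5R)-1,3,4,5-tetrahydroxycyclohexane-1-carboxylic acid (1-OH, 3-OH, 4-OH on one face; 5-OH and CO2H on the other) | O[C@H]1[C@H](O)C[C@](O)(C(=O)O)C[C@H]1O | starting material
2 | 1,5-quinide, (1S,3R,4R,5R)-1,3,4-trihydroxy-6-oxabicyclo[3.2.1]octan-7-one (lactone from CO2H to O5; 3-OH equatorial, 4-OH axial) | O[C@H]1[C@H](O2)C[C@](O)(C2=O)C[C@H]1O | intermediate
3 | 4-benzyloxy-3-methoxybenzaldehyde (O-benzylvanillin) | O=Cc1ccc(OCc2ccccc2)c(OC)c1 | starting material
4 | 5-(4-benzyloxy-3-methoxybenzoyl)-1,4-dimethyl-1,2,4-triazolium iodide (acyl azolium) | C[n+]1ncn(C)c1C(=O)c1ccc(OCc2ccccc2)c(OC)c1.[I-] | intermediate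
5 | 3-O-(4-benzyloxy-3-methoxybenzoyl)-1,5-quinide (ester on O3; 1-OH and 4-OH free; ring configuration of 2) | O[C@H]1[C@H](O2)C[C@](O)(C2=O)C[C@H]1OC(=O)c1ccc(OCc2ccccc2)c(OC)c1 | intermediate
6 | 3,4-bis-O-(4-benzyloxy-3-methoxybenzoyl)-1,5-quinide (esters on O3 and O4, cis; 1-OH free; ring configuration of 2) | COc1cc(C(=O)O[C@H]2[C@H](O3)C[C@](O)(C3=O)C[C@H]2OC(=O)c2ccc(OCc3ccccc3)c(OC)c2)ccc1OCc1ccccc1 | intermediate
7 | 3,4-di-O-vanilloyl-1,5-quinide (as 6 with both phenols free) | COc1cc(C(=O)O[C@H]2[C@H](O3)C[C@](O)(C3=O)C[C@H]2OC(=O)c2ccc(O)c(OC)c2)ccc1O | intermediate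
8 | Burkinabin A, 3,4-di-O-vanilloyl-(−)-quinic acid, (1R,3R,4S,5R)-1,5-dihydroxy-3,4-bis[(4-hydroxy-3-methoxybenzoyl)oxy]cyclohexane-1-carboxylic acid | COc1cc(C(=O)O[C@H]2[C@H](O)C[C@](O)(C(=O)O)C[C@H]2OC(=O)c2ccc(O)c(OC)c2)ccc1O | target

**Totals**
Total step count: 3. Longest linear sequence: 3 (1 → 2 → 6 → 8). All four stereocentres come from 1; every step makes or breaks only acyl C–O or benzyl C–O bonds, never a bond at a ring carbon.

**Steps most likely to fail, and fallbacks**

Step 2 (the proposed new method, highest risk). The reaction may stall at mono-ester 5 because the axial 4-OH next to the new aroyl group is slow towards the acyl azolium. DBU or the free carbene may also open or oligomerise the lactone, and traces of water divert 4 to the acid. The fallback uses known chemistry, sets out from 3 and comes back at 6. Pinnick oxidation of 3 (NaClO2, NaH2PO4, 2-methyl-2-butene, t-BuOH/H2O, rt) gives 4-benzyloxy-3-methoxybenzoic acid F1. Oxalyl chloride with catalytic DMF in CH2Cl2 converts it into 4-benzyloxy-3-methoxybenzoyl chloride F2. Quinide 2 is then acylated with F2 (2.2 equiv) in pyridine/CH2Cl2 with 4-(dimethylamino)pyridine (10 mol %) at 0 °C → rt to give 6. The tertiary 1-OH is the slowest hydroxyl, so stoichiometry and temperature limit over-acylation, and any tri-ester is removed by chromatography.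

Step 3. The acid hydrolysis is an equilibrium and may leave lactone 7. Long exposure may also cause some 4→5 acyl migration or ester cleavage. The fallback sets out from 6 and comes back at 8, opening the lactone irreversibly before the phenols are unmasked. LiOH (1.05 equiv) in THF/H2O at 0 °C for a short time, then acidification to pH 2 with 1 M HCl, saponifies the strained α-hydroxy lactone much faster than the hindered, electron-rich secondary aroyl esters. With the phenols still benzylated only one equivalent of base is consumed. This gives 3,4-bis-O-(4-benzyloxy-3-methoxybenzoyl)-(−)-quinic acid F3. Neutral hydrogenolysis (H2, Pd/C, EtOAc/MeOH, rt) then gives 8.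

Step 1. Lactonisation may be incomplete, and the water-soluble 2 is awkward to separate from 1. The fallback sets out from 1 and comes back at 2. 2,2-Dimethoxypropane and TsOH·H2O in refluxing acetone give the crystalline, lipophilic 3,4-O-isopropylidene-1,5-quinide F4, which is easily purified. TFA/H2O 9:1 at 0 °C → rt then removes the acetonide without opening the lactone and gives 2.

**Further compounds**
F1 | step 2 | 4-benzyloxy-3-methoxybenzoic acid | O=C(O)c1ccc(OCc2ccccc2)c(OC)c1
F2 | step 2 | 4-benzyloxy-3-methoxybenzoyl chloride | O=C(Cl)c1ccc(OCc2ccccc2)c(OC)c1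
F3 | step 3 | 3,4-bis-O-(4-benzyloxy-3-methoxybenzoyl)-(−)-quinic acid (ring configuration of 1; 1-OH, 5-OH and CO2H free) | COc1cc(C(=O)O[C@H]2[C@H](O)C[C@](O)(C(=O)O)C[C@H]2OC(=O)c2ccc(OCc3ccccc3)c(OC)c2)ccc1OCc1ccccc1
F4 | step 1 | 3,4-O-isopropylidene-1,5-quinide (acetonide on the cis O3/O4 pair; ring configuration of 2) | CC1(C)O[C@H]2[C@H](O3)C[C@](O)(C3=O)C[C@H]2O1
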